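**Plan**
- The target is an unsubstituted 27-membered lactone ring (C1–C26 plus the ring oxygen; C1 = carbonyl, C26 = OCH2) with no stereocentre. Retrosynthetically, C13–C16 is raised to a conjugated 1,3-diyne, the ring is cut at the central sp–sp bond C14–C15, then at the ester bond C1–O, and last at C12–C13 and C16–C17.
- Enabling feature: C14–C15 lies opposite the O–C1 ester bond of the all-methylene ring. The cut leaves a C14 acyl arm and a C12 alkoxy arm, each ending in a terminal alkyne carbon, and the straight C13–C16 diyne rod fits a 27-membered ring without strain.
- Forward: two acetylide alkylations of commercial ω-bromides give tetradec-13-ynoic acid and dodec-11-yn-1-ol; esterification joins the chain; copper-mediated oxidative alkyne coupling closes the only ring; hydrogenation removes the diyne.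
- Stereochemistry: none to set, and the alkyne oxidation level avoids any alkene-geometry question.

Key step: step 4

Remark: lithium acetylide–ethylenediamine complex is counted as a commercial starting material (2). Carboxylate and alkoxide salts formed during the alkylations are written as the neutral compounds obtained after acidic work-up.

**Step 1**
Reactants: 1 12-bromododecanoic acid; 2 lithium acetylide–ethylenediamine complex
Product: 3 tetradec-13-ynoic acid
Conditions: 2 (3.5 equiv), DMSO (THF co-solvent), 0–5 °C → rt; then 1 M HCl
Reagents that add atoms: lithium acetylide–ethylenediamine complex (2), [Li]C#C.NCCN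
Why: Acetylide alkylation (SN2), in which the first equivalent of 2 only converts the acid into its carboxylate and further lithium acetylide in DMSO should displace the unhindered primary bromide at C12, the standard way from ω-bromo acids to ω-alkynoic acids.

**Step 2**
Reactants: 4 10-bromodecan-1-ol; 2 lithium acetylide–ethylenediamine complex
Product: 5 dodec-11-yn-1-ol
Conditions: 2 (3 equiv), DMSO (THF co-solvent), 0–5 °C → rt; then 1 M HCl
Reagents that add atoms: lithium acetylide–ethylenediamine complex (2), [Li]C#C.NCCN
Why: Acetylide alkylation (SN2) of the primary bromide, with one equivalent of reagent consumed by the hydroxyl group and the soft acetylide expected to outcompete the alkoxide as nucleophile in DMSO.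

**Step 3**
Reactants: 3 tetradec-13-ynoic acid; 5 dodec-11-yn-1-ol
Product: 6 dodec-11-yn-1-yl tetradec-13-ynoate
Conditions: DCC (1.1 equiv), DMAP (0.1 equiv), CH2Cl2, 0 °C → rt
Reagents that add atoms: none
Why: Steglich esterification, in which DCC activates 3 as the O-acylisourea and DMAP relays the acyl group to the primary alcohol 5, while both terminal alkynes are inert under these near-neutral conditions.

**Step 4**
Reactants: 6 dodec-11-yn-1-yl tetradec-13-ynoate
Product: 7 oxacycloheptacosa-14,16-diyn-2-one (hexacosa-13,15-diyn-26-olide)
Conditions: Cu(OAc)2 (8 equiv), pyridine/Et2O 5:1, 45 °C, syringe-pump addition of 6 over 24 h (final concentration about 1 mM)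
Reagents that add atoms: none
Why: Pyridine-assisted cupration of both terminal C–H bonds gives copper acetylides at C14 and C15, and one-electron oxidation by Cu(II) followed by reductive elimination from a dinuclear copper acetylide joins the two sp carbons as the C14–C15 bond while copper leaves as Cu(I). The closest known reaction type is the Eglinton (Glaser-type) oxidative macrocyclisation of ester-linked α,ω-diynes to large-ring 1,3-diyne lactones. The 27-membered ring is closed end to end by head-to-head coupling of the two chain termini, both triple bonds becoming endocyclic, and the linear C13–C16 rod should be accommodated without strain in a ring of this size. No stereocentre is created and, unlike an alkene-forming closure, no E/Z question arises. The selectivity needed is ring closure over intermolecular coupling to the cyclic dimer and linear oligomers; it is secured by slow addition of 6 into a large excess of Cu(OAc)2, which keeps the stationary concentration of free diyne very low, and by a substrate that offers only two reactive sites, its terminal alkynes. The isolated ester and the methylene chains are inert to Cu(OAc)2 in pyridine.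

**Step 5**
Reactants: 7 oxacycloheptacosa-14,16-diyn-2-one
Product: 8 26-hexacosanolide (oxacycloheptacosan-2-one)
Conditions: H2 (1–3 atm), 10% Pd/C, EtOAc, rt
Reagents that add atoms: none
Why: Heterogeneous catalytic hydrogenation should saturate both triple bonds of the conjugated diyne (four equivalents of H2) without touching the lactone, removing the unsaturation that served only to enable ring closure.

**Compound list**
1 | 12-bromododecanoic acid | O=C(O)CCCCCCCCCCCBr | starting material
2 | lithium acetylide–ethylenediamine complex | [Li]C#C.NCCN | starting material
3 | tetradec-13-ynoic acid | O=C(O)CCCCCCCCCCCC#C | intermediate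
4 | 10-bromodecan-1-ol | OCCCCCCCCCCBr | starting material
5 | dodec-11-yn-1-ol | OCCCCCCCCCCC#C | intermediate
6 | dodec-11-yn-1-yl tetradec-13-ynoate | C#CCCCCCCCCCCCC(=O)OCCCCCCCCCCC#C | intermediate
7 | oxacycloheptacosa-14,16-diyn-2-one (27-membered lactone, conjugated diyne at C13–C16 of the acid-numbered chain) | O=C1CCCCCCCCCCCC#CC#CCCCCCCCCCCO1 | intermediate
8 | 26-hexacosanolide (oxacycloheptacosan-2-one, achiral) | O=C1CCCCCCCCCCCCCCCCCCCCCCCCCO1 | target

**Totals**
Total step count: 5. Longest linear sequence: 4 steps (step 1 or 2, then steps 3, 4, 5).

**Steps most likely to fail**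

Step 4. Intermolecular oxidative coupling may outrun ring closure, so that the cyclic dimer and linear oligodiynes form in place of the monomeric ring. The fallback makes the C14–C15 bond intermolecularly and closes the ring at the ester instead; it sets out from 3 and 5 and comes back at 8, bypassing 6 and 7. Bromination of 5 at the alkyne terminus (NBS, cat. AgNO3, acetone, rt) should give 12-bromododec-11-yn-1-ol F1. Cadiot–Chodkiewicz coupling of F1 with 3 (cat. CuCl, NH2OH·HCl, aq. EtNH2, MeOH, 0 °C → rt) should give 26-hydroxyhexacosa-13,15-diynoic acid F2. Hydrogenation (H2, Pd/C, THF/EtOAc, 40 °C) should give 26-hydroxyhexacosanoic acid F3. Yamaguchi macrolactonisation of F3 (2,4,6-trichlorobenzoyl chloride, Et3N, THF; then slow addition to DMAP in toluene at reflux) should deliver 8.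

Step 1. Substitution on the sparingly soluble carboxylate salt may be slow, so that elimination of HBr and base-induced migration of the new triple bond along the chain take over. The fallback moves the alkylation to the alcohol oxidation level and installs the carboxyl group afterwards; it sets out from 1 and comes back at 3. Borane reduction of 1 (BH3·THF, 0 °C → rt), which spares the primary bromide, should give 12-bromododecan-1-ol F4. Alkylation of F4 with 2 under the conditions of step 2 should give tetradec-13-yn-1-ol F5. Jones oxidation of F5 (CrO3, H2SO4, acetone, 0 °C) should return 3.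

Step 2. The lithium alkoxide may be O-alkylated by a second molecule of bromide (ether oligomers), and the terminal triple bond may migrate under the strongly basic conditions. The fallback masks both the hydroxyl group and the alkyne terminus; it sets out from 4 and comes back at 5. Protection of 4 (3,4-dihydro-2H-pyran, PPTS, CH2Cl2, rt) should give 2-[(10-bromodecyl)oxy]tetrahydro-2H-pyran F6. Alkylation of lithium (trimethylsilyl)acetylide with F6 (TMS-acetylene, n-BuLi, THF/DMPU, −78 °C → rt) should give trimethyl[12-(tetrahydro-2H-pyran-2-yloxy)dodec-1-yn-1-yl]silane F7, whose silyl cap blocks alkyne migration. Desilylation (K2CO3, MeOH, rt) should give 2-(dodec-11-yn-1-yloxy)tetrahydro-2H-pyran F8. Acetal cleavage of F8 (TsOH·H2O, MeOH, rt) should return 5.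

**Further compounds**
F1 | step 4 | 12-bromododec-11-yn-1-ol | OCCCCCCCCCCC#CBr
F2 | step 4 | 26-hydroxyhexacosa-13,15-diynoic acid | O=C(O)CCCCCCCCCCCC#CC#CCCCCCCCCCCO
F3 | step 4 | 26-hydroxyhexacosanoic acid | O=C(O)CCCCCCCCCCCCCCCCCCCCCCCCCO
F4 | step 1 | 12-bromododecan-1-ol | OCCCCCCCCCCCCBr
F5 | step 1 | tetradec-13-yn-1-ol | OCCCCCCCCCCCCC#C
F6 | step 2 | 2-[(10-bromodecyl)oxy]tetrahydro-2H-pyran | BrCCCCCCCCCCOC1CCCCO1
F7 | step 2 | trimethyl[12-(tetrahydro-2H-pyran-2-yloxy)dodec-1-yn-1-yl]silane | C[Si](C)(C)C#CCCCCCCCCCCOC1CCCCO1
F8 | step 2 | 2-(dodec-11-yn-1-yloxy)tetrahydro-2H-pyran | C#CCCCCCCCCCCOC1CCCCO1
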